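**Retrosynthetic overview**
1. The strategy rests on the four-carbon chain C2–C3–C3'–C2' that links the two lactones: it is a succinic acid unit. Each lactone ring O1–C2(=O)–C3–C4–C4a–C8a is the retron of an azolium enolate plus o-quinone methide [4+2], and each 3,4-cis pair is its endo outcome.
2. Target 27 comes from octabenzyl ether 26 by global hydrogenolysis; 26 comes from ring B lactone acetic acid 18 and ring A sulfone 23 by the second carbene-catalysed [4+2] (sets C3 and C4).
3. Acid 18 comes from mono-tert-butyl succinate 14 and ring B sulfone 13 by the first carbene-catalysed [4+2] (sets C3' and C4'), then tert-butyl ester cleavage.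
4. Sulfones 13 and 23 come from salicylaldehydes 9 and 21 and one stock solution of aryl Grignard reagent 11 (from bromide 10); 9 derives from 2,3,4-trihydroxybenzaldehyde by two oxidation/ortho-formylation rounds, 21 from 2,4,6-trihydroxybenzaldehyde.
5. Both arenes are bought; only the lactone rings are built, ring B first and ring A last.

Key step: step 16

Remark on the chemistry: the (5aS,10bR) aminoindanol-derived triazolium salt is assumed to deliver the (3R,4R) lactone 17; if its sense of induction is the opposite, the two catalyst enantiomers are exchanged between steps 10 and 16.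

**Step 1**
Reactants: 1 2,3,4-trihydroxybenzaldehyde
Product: 2 2,3,4-tris(benzyloxy)benzaldehyde
Conditions: BnBr (3.5 equiv), K2CO3 (4 equiv), DMF, 60 °C
Reagents that add atoms: benzyl bromide, BrCc1ccccc1
Why: Williamson etherification of all three phenols, with warming so that the hydrogen-bonded 2-OH is alkylated as well.

**Step 2**
Reactants: 2 2,3,4-tris(benzyloxy)benzaldehyde
Product: 4 2,3,4-tris(benzyloxy)phenol, via aryl formate 3 (not isolated)
Conditions: mCPBA (1.3 equiv), CH2Cl2, 0 °C to rt; then K2CO3 (cat.), MeOH, rt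
Reagents that add atoms: mCPBA, OOC(=O)c1cccc(Cl)c1
Why: Baeyer–Villiger (Dakin-type) oxidation in which the aryl group, activated by ortho and para alkoxy donors, migrates in preference to hydride, and the resulting formate is removed by carbonate-catalysed methanolysis.

**Step 3**
Reactants: 4 2,3,4-tris(benzyloxy)phenol
Product: 5 3,4,5-tris(benzyloxy)-2-hydroxybenzaldehyde
Conditions: anhydrous MgCl2 (2 equiv), Et3N (4 equiv), paraformaldehyde (6 equiv), MeCN, reflux; 1 M HCl work-up
Reagents that add atoms: paraformaldehyde (as formaldehyde), C=O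
Why: magnesium-mediated ortho-formylation (Casnati–Skattebøl), in which the magnesium phenoxide delivers formaldehyde to the only free ortho carbon and a second formaldehyde oxidises the benzylic alkoxide to the aldehyde.

**Step 4**
Reactants: 5 3,4,5-tris(benzyloxy)-2-hydroxybenzaldehyde
Product: 6 2,3,4,5-tetrakis(benzyloxy)benzaldehyde
Conditions: BnBr (1.3 equiv), K2CO3 (2 equiv), DMF, 60 °C
Reagents that add atoms: benzyl bromide, BrCc1ccccc1
Why: Williamson etherification of the chelated phenol, which protects it before the second oxidation round.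

**Step 5**
Reactants: 6 2,3,4,5-tetrakis(benzyloxy)benzaldehyde
Product: 8 2,3,4,5-tetrakis(benzyloxy)phenol, via aryl formate 7 (not isolated)
Conditions: mCPBA (1.3 equiv), CH2Cl2, 0 °C to rt; then K2CO3 (cat.), MeOH, rt
Reagents that add atoms: mCPBA, OOC(=O)c1cccc(Cl)c1
Why: second Baeyer–Villiger oxidation, again favoured by the ortho and para benzyloxy donors on the migrating ring, followed by methanolysis of the formate.

**Step 6**
Reactants: 8 2,3,4,5-tetrakis(benzyloxy)phenol
Product: 9 2,3,4,5-tetrakis(benzyloxy)-6-hydroxybenzaldehyde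
Conditions: anhydrous MgCl2 (2 equiv), Et3N (4 equiv), paraformaldehyde (8 equiv), MeCN, reflux; 1 M HCl work-up
Reagents that add atoms: paraformaldehyde (as formaldehyde), C=O
Why: the same chelation-directed ortho-formylation, which can only occur at the single unsubstituted ring carbon next to the phenol.

**Step 7**
Reactants: 10 1-(benzyloxy)-4-bromobenzene
Product: 11 4-(benzyloxy)phenylmagnesium bromide (titrated stock solution in THF, kept under argon and used in steps 8 and 14)
Conditions: Mg turnings (1.2 equiv), I2 (one crystal), THF, reflux, then rt; titration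
Reagents that add atoms: magnesium, [Mg]
Why: Grignard reagent formation by insertion of magnesium metal into the aryl C–Br bond, which the benzyl ether tolerates; one batch is prepared because both salicylaldehydes need the same aryl nucleophile.

**Step 8**
Reactants: 9 2,3,4,5-tetrakis(benzyloxy)-6-hydroxybenzaldehyde; 11 4-(benzyloxy)phenylmagnesium bromide
Product: 12 racemic 2,3,4,5-tetrakis(benzyloxy)-6-{[4-(benzyloxy)phenyl](hydroxy)methyl}phenol
Conditions: 11 (2.6 equiv, THF solution from step 7), THF, 0 °C to rt; sat. aq. NH4Cl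
Reagents that add atoms: none
Why: Grignard addition in which the first equivalent of 11 deprotonates the phenol and the second adds to the chelated aldehyde to give the benzhydrol, whose configuration is irrelevant because it is erased later.

**Step 9**
Reactants: 12 racemic ring B benzhydrol
Product: 13 racemic 2,3,4,5-tetrakis(benzyloxy)-6-{[4-(benzyloxy)phenyl](4-methylbenzenesulfonyl)methyl}phenol
Conditions: 4-methylbenzenesulfinic acid (1.5 equiv), CH2Cl2, rt
Reagents that add atoms: 4-methylbenzenesulfinic acid, Cc1ccc(cc1)S(=O)O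
Why: acid-promoted SN1 exchange, in which the sulfinic acid ionises the doubly stabilised benzhydrol and the sulfinate recombines at sulfur to give the thermodynamically favoured, bench-stable sulfone.

**Step 10**
Reactants: 13 racemic ring B sulfone; 14 mono-tert-butyl succinate
Product: 17 tert-butyl 2-[(3R,4R)-5,6,7,8-tetrakis(benzyloxy)-4-[4-(benzyloxy)phenyl]-2-oxo-3,4-dihydro-2H-chromen-3-yl]acetate (3,4-cis), via acyl imidazole 15 (not isolated), via ring B o-quinone methide 16 (not isolated)
Conditions: 14 (1.5 equiv), 1,1'-carbonyldiimidazole (1.4 equiv), THF, rt; then 13 added in portions, (5aS,10bR)-2-(2,4,6-trimethylphenyl)-5a,10b-dihydro-4H,6H-indeno[2,1-b][1,2,4]triazolo[4,3-d][1,4]oxazin-2-ium tetrafluoroborate (15 mol %), Cs2CO3 (2.5 equiv), THF/toluene, 4 Å molecular sieves, 0 °C to rt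
Reagents that add atoms: none
Why: carbene-catalysed azolium enolate plus o-quinone methide formal [4+2], in which the carbene turns 15 into the (Z)-azolium enolate, Cs2CO3 releases the (E)-o-quinone methide 16 from 13, the chiral carbene fixes the enolate face (C3') and the endo approach fixes the cis C3'–C4' relation, while the racemic sulfone carbon is erased in planar 16.

**Step 11**
Reactants: 17 cis ring B lactone tert-butyl ester
Product: 18 2-[(3R,4R)-5,6,7,8-tetrakis(benzyloxy)-4-[4-(benzyloxy)phenyl]-2-oxo-3,4-dihydro-2H-chromen-3-yl]acetic acid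
Conditions: TFA/CH2Cl2 (1:4), Et3SiH (3 equiv), 0 °C
Reagents that add atoms: none
Why: acidolysis of the tert-butyl ester, with the silane trapping the tert-butyl cation so that the electron-rich arenes are not alkylated; the aryl benzyl ethers, the lactone and its cis centres should tolerate cold dilute acid.

**Step 12**
Reactants: 19 2,4,6-trihydroxybenzaldehyde
Product: 20 2,4,6-tris(benzyloxy)benzaldehyde
Conditions: BnBr (3.5 equiv), K2CO3 (4 equiv), DMF, rt to 60 °C
Reagents that add atoms: benzyl bromide, BrCc1ccccc1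
Why: Williamson etherification, with the formyl group reducing the tendency of the phloroglucinol core to alkylate at carbon.

**Step 13**
Reactants: 20 2,4,6-tris(benzyloxy)benzaldehyde
Product: 21 4,6-bis(benzyloxy)-2-hydroxybenzaldehyde
Conditions: MgBr2·OEt2 (2 equiv), toluene/Et2O, 70 °C; 1 M HCl work-up
Reagents that add atoms: none
Why: chelation-directed dealkylation, in which magnesium bound between the carbonyl oxygen and one ortho ether oxygen activates only that benzyl group for bromide attack, and the resulting magnesium phenoxide chelate protects the second ortho ether.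

**Step 14**
Reactants: 21 4,6-bis(benzyloxy)-2-hydroxybenzaldehyde; 11 4-(benzyloxy)phenylmagnesium bromide
Product: 22 racemic 3,5-bis(benzyloxy)-2-{[4-(benzyloxy)phenyl](hydroxy)methyl}phenol
Conditions: 11 (2.6 equiv, THF solution from step 7), THF, 0 °C to rt; sat. aq. NH4Cl
Reagents that add atoms: none
Why: Grignard addition to the salicylaldehyde after deprotonation of the phenol by the first equivalent, as in step 8.

**Step 15**
Reactants: 22 racemic ring A benzhydrol
Product: 23 racemic 3,5-bis(benzyloxy)-2-{[4-(benzyloxy)phenyl](4-methylbenzenesulfonyl)methyl}phenol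
Conditions: 4-methylbenzenesulfinic acid (2 equiv), CH2Cl2, 0 °C to rt
Reagents that add atoms: 4-methylbenzenesulfinic acid, Cc1ccc(cc1)S(=O)O
Why: the same SN1 exchange of the benzhydrol OH for sulfinate as in step 9, with the excess of soft sulfur nucleophile outcompeting attack by the nucleophilic phloroglucinol ring carbons.

**Step 16**
Reactants: 18 ring B lactone acetic acid; 23 racemic ring A sulfone
Product: 26 (3R,4S,3'S,4'R)-5,7,5',6',7',8'-hexakis(benzyloxy)-4,4'-bis[4-(benzyloxy)phenyl]-3,3',4,4'-tetrahydro-2H,2'H-[3,3'-bichromene]-2,2'-dione, via acyl imidazole 24 (not isolated), via ring A o-quinone methide 25 (not isolated)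
Conditions: 18, 1,1'-carbonyldiimidazole (1.0 equiv), THF, rt; then 23 (1.2 equiv) added slowly, (5aR,10bS)-2-(2,4,6-trimethylphenyl)-5a,10b-dihydro-4H,6H-indeno[2,1-b][1,2,4]triazolo[4,3-d][1,4]oxazin-2-ium tetrafluoroborate (20 mol %), Cs2CO3 (2.5 equiv), THF/toluene, 4 Å molecular sieves, 0 °C to rt
Reagents that add atoms: none
Why: CDI converts 18 into acyl imidazole 24, which the free carbene turns into an acyl azolium that is deprotonated at its alpha-CH2 to the (Z)-azolium enolate, while Cs2CO3 expels sulfinate from 23 (E1cB) to give the (E)-o-quinone methide 25, and the two combine in an endo, asynchronous inverse-demand oxa-Diels–Alder reaction. The closest known reaction type is the carbene-catalysed azolium enolate plus o-quinone methide formal [4+2] that gives cis-3,4-disubstituted dihydrocoumarins from activated aliphatic acids and 2-(sulfonylalkyl)phenols. Lactone ring A (O1–C2–C3–C4–C4a–C8a) closes by this [4+2] cycloaddition: C3 bonds to the methide carbon C4 with rearomatisation of the arene, and the phenoxide O1 then acylates at C2 (6-exo-trig addition–elimination in the stepwise view), which releases the carbene. C3 (R) is set by the chiral carbene, whose indane wall shields one enolate face, and C4 (S) follows from the endo approach of the (E)-methide, which places the aryl group and C3' cis. The step needs site-selective enolisation, enolate-face selectivity that is not overridden by the adjacent C3' centre, and endo selectivity against the thermodynamic trans preference; these rest on the acyl azolium alpha-CH2 being far more acidic than the lactone C3'-H, on using the enantiomer of the step 10 catalyst because the two halves are pseudo-mirror images (3R,4S against 3'S,4'R), and on irreversible kinetic trapping by aromatisation at or below room temperature.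

**Step 17**
Reactants: 26 octabenzyl ether
Product: 27 (3R,4S,3'S,4'R)-5,7,5',6',7',8'-hexahydroxy-4,4'-bis(4-hydroxyphenyl)-3,3',4,4'-tetrahydro-2H,2'H-[3,3'-bichromene]-2,2'-dione (target CNP0064734.3)
Conditions: H2 (1 atm), 10% Pd/C, degassed THF/EtOAc, rt; filtration and concentration under argon
Reagents that add atoms: none
Why: neutral hydrogenolysis of the eight benzyl aryl ethers in non-nucleophilic solvents, which leaves the aryl lactones and the four C–H stereocentres untouched, while exclusion of oxygen protects the tetrahydroxy arene.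

**Compound list**
1 | 2,3,4-trihydroxybenzaldehyde | O=Cc1ccc(O)c(O)c1O | starting material
2 | 2,3,4-tris(benzyloxy)benzaldehyde | O=Cc1ccc(OCc2ccccc2)c(OCc2ccccc2)c1OCc1ccccc1 | intermediate
3 | 2,3,4-tris(benzyloxy)phenyl formate | O=COc1ccc(OCc2ccccc2)c(OCc2ccccc2)c1OCc1ccccc1 | intermediate
4 | 2,3,4-tris(benzyloxy)phenol | Oc1ccc(OCc2ccccc2)c(OCc2ccccc2)c1OCc1ccccc1 | intermediate
5 | 3,4,5-tris(benzyloxy)-2-hydroxybenzaldehyde | O=Cc1cc(OCc2ccccc2)c(OCc2ccccc2)c(OCc2ccccc2)c1O | intermediate
6 | 2,3,4,5-tetrakis(benzyloxy)benzaldehyde | O=Cc1cc(OCc2ccccc2)c(OCc2ccccc2)c(OCc2ccccc2)c1OCc1ccccc1 | intermediate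
7 | 2,3,4,5-tetrakis(benzyloxy)phenyl formate | O=COc1cc(OCc2ccccc2)c(OCc2ccccc2)c(OCc2ccccc2)c1OCc1ccccc1 | intermediate
8 | 2,3,4,5-tetrakis(benzyloxy)phenol | Oc1cc(OCc2ccccc2)c(OCc2ccccc2)c(OCc2ccccc2)c1OCc1ccccc1 | intermediate
9 | 2,3,4,5-tetrakis(benzyloxy)-6-hydroxybenzaldehyde | O=Cc1c(O)c(OCc2ccccc2)c(OCc2ccccc2)c(OCc2ccccc2)c1OCc1ccccc1 | intermediate
10 | 1-(benzyloxy)-4-bromobenzene | Brc1ccc(OCc2ccccc2)cc1 | starting material
11 | 4-(benzyloxy)phenylmagnesium bromide | Br[Mg]c1ccc(OCc2ccccc2)cc1 | intermediate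
12 | racemic 2,3,4,5-tetrakis(benzyloxy)-6-{[4-(benzyloxy)phenyl](hydroxy)methyl}phenol | OC(c1ccc(OCc2ccccc2)cc1)c1c(O)c(OCc2ccccc2)c(OCc2ccccc2)c(OCc2ccccc2)c1OCc1ccccc1 | intermediate
13 | racemic 2,3,4,5-tetrakis(benzyloxy)-6-{[4-(benzyloxy)phenyl](4-methylbenzenesulfonyl)methyl}phenol | Cc1ccc(cc1)S(=O)(=O)C(c1ccc(OCc2ccccc2)cc1)c1c(O)c(OCc2ccccc2)c(OCc2ccccc2)c(OCc2ccccc2)c1OCc1ccccc1 | intermediate
14 | mono-tert-butyl succinate (4-tert-butoxy-4-oxobutanoic acid) | CC(C)(C)OC(=O)CCC(O)=O | starting material
15 | tert-butyl 4-(1H-imidazol-1-yl)-4-oxobutanoate | CC(C)(C)OC(=O)CCC(=O)n1ccnc1 | intermediate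
16 | (6E)-2,3,4,5-tetrakis(benzyloxy)-6-[4-(benzyloxy)benzylidene]cyclohexa-2,4-dien-1-one | c1ccc(cc1)COc1ccc(cc1)/C=C1/C(=O)C(OCc2ccccc2)=C(OCc2ccccc2)C(OCc2ccccc2)=C1OCc1ccccc1 | intermediate
17 | tert-butyl 2-[(3R,4R)-5,6,7,8-tetrakis(benzyloxy)-4-[4-(benzyloxy)phenyl]-2-oxo-3,4-dihydro-2H-chromen-3-yl]acetate | CC(C)(C)OC(=O)C[C@H]1C(=O)Oc2c(OCc3ccccc3)c(OCc3ccccc3)c(OCc3ccccc3)c(OCc3ccccc3)c2[C@H]1c1ccc(OCc2ccccc2)cc1 | intermediate
18 | 2-[(3R,4R)-5,6,7,8-tetrakis(benzyloxy)-4-[4-(benzyloxy)phenyl]-2-oxo-3,4-dihydro-2H-chromen-3-yl]acetic acid | OC(=O)C[C@H]1C(=O)Oc2c(OCc3ccccc3)c(OCc3ccccc3)c(OCc3ccccc3)c(OCc3ccccc3)c2[C@H]1c1ccc(OCc2ccccc2)cc1 | intermediate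
19 | 2,4,6-trihydroxybenzaldehyde | O=Cc1c(O)cc(O)cc1O | starting material
20 | 2,4,6-tris(benzyloxy)benzaldehyde | O=Cc1c(OCc2ccccc2)cc(OCc2ccccc2)cc1OCc1ccccc1 | intermediate
21 | 4,6-bis(benzyloxy)-2-hydroxybenzaldehyde | O=Cc1c(O)cc(OCc2ccccc2)cc1OCc1ccccc1 | intermediate
22 | racemic 3,5-bis(benzyloxy)-2-{[4-(benzyloxy)phenyl](hydroxy)methyl}phenol | OC(c1ccc(OCc2ccccc2)cc1)c1c(O)cc(OCc2ccccc2)cc1OCc1ccccc1 | intermediate
23 | racemic 3,5-bis(benzyloxy)-2-{[4-(benzyloxy)phenyl](4-methylbenzenesulfonyl)methyl}phenol | Cc1ccc(cc1)S(=O)(=O)C(c1ccc(OCc2ccccc2)cc1)c1c(O)cc(OCc2ccccc2)cc1OCc1ccccc1 | intermediate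
24 | 1-{2-[(3R,4R)-5,6,7,8-tetrakis(benzyloxy)-4-[4-(benzyloxy)phenyl]-2-oxo-3,4-dihydro-2H-chromen-3-yl]acetyl}-1H-imidazole | O=C(C[C@H]1C(=O)Oc2c(OCc3ccccc3)c(OCc3ccccc3)c(OCc3ccccc3)c(OCc3ccccc3)c2[C@H]1c1ccc(OCc2ccccc2)cc1)n1ccnc1 | intermediate
25 | (6E)-3,5-bis(benzyloxy)-6-[4-(benzyloxy)benzylidene]cyclohexa-2,4-dien-1-one | c1ccc(cc1)COc1ccc(cc1)/C=C1/C(=O)C=C(OCc2ccccc2)C=C1OCc1ccccc1 | intermediate
26 | (3R,4S,3'S,4'R)-5,7,5',6',7',8'-hexakis(benzyloxy)-4,4'-bis[4-(benzyloxy)phenyl]-3,3',4,4'-tetrahydro-2H,2'H-[3,3'-bichromene]-2,2'-dione | O=C1Oc2cc(OCc3ccccc3)cc(OCc3ccccc3)c2[C@H](c2ccc(OCc3ccccc3)cc2)[C@@H]1[C@H]1C(=O)Oc2c(OCc3ccccc3)c(OCc3ccccc3)c(OCc3ccccc3)c(OCc3ccccc3)c2[C@H]1c1ccc(OCc2ccccc2)cc1 | intermediate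
27 | (3R,4S,3'S,4'R)-5,7,5',6',7',8'-hexahydroxy-4,4'-bis(4-hydroxyphenyl)-3,3',4,4'-tetrahydro-2H,2'H-[3,3'-bichromene]-2,2'-dione | O=C1Oc2cc(O)cc(O)c2[C@H](c2ccc(O)cc2)[C@@H]1[C@H]1C(=O)Oc2c(O)c(O)c(O)c(O)c2[C@H]1c1ccc(O)cc1 | target

**Step count**
Total: 17 steps. Longest linear sequence: 12 steps (steps 1 to 6, 8 to 11, then 16 and 17).

**Steps most likely to fail**

Step 16. The union may be slow or unselective: the enolate is beta-branched and carries the bulky, fully substituted ring B lactone, the catalyst may be opposed by the adjacent C3' centre, and carbonate or the carbene may epimerise or open the existing cis lactone over a long reaction time. The fallback reverses the order of the annulations. It sets out from 23 and 14: acyl imidazole 15 and o-quinone methide 25 are combined under the conditions of step 10, but with (5aR,10bS)-2-(2,4,6-trimethylphenyl)-5a,10b-dihydro-4H,6H-indeno[2,1-b][1,2,4]triazolo[4,3-d][1,4]oxazin-2-ium tetrafluoroborate, to give tert-butyl 2-[(3S,4S)-5,7-bis(benzyloxy)-4-[4-(benzyloxy)phenyl]-2-oxo-3,4-dihydro-2H-chromen-3-yl]acetate F1. Acidolysis as in step 11 gives the ring A lactone acetic acid F2, and CDI gives its acyl imidazole F3. F3 is then annulated with the ring B o-quinone methide 16 (from 13 and Cs2CO3) under the (5aS,10bR) enantiomer of that triazolium tetrafluoroborate, which returns to the route at 26. In this order the enolate carries the smaller ring A lactone (no substituents at C6 and C8), and a different lactone and a different lactone/methide pairing face the basic conditions.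

Step 10. The pentasubstituted, very electron-rich methide 16 may form slowly or oligomerise, phenol 13 may be acylated at oxygen by acyl imidazole 15, and the plain aliphatic acyl azolium may enolise too slowly. The fallback reaches the same azolium enolate by internal redox of an enal and not by deprotonation of an activated acid. It sets out from 13, which is treated with bought tert-butyl (E)-4-oxobut-2-enoate F4, the (5aS,10bR) triazolium tetrafluoroborate of step 10 and Cs2CO3 in toluene. The carbene adds to the aldehyde, the homoenolate is protonated at the ester-bearing beta carbon, and the resulting azolium enolate undergoes the same endo [4+2] with 16. No acylating agent is present, and the route is rejoined at 17.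

Step 17. Cleavage of eight benzyl ethers may stall as the product becomes polar and binds to the catalyst, and the tetrahydroxy arene may be oxidised during filtration. The fallback is a non-reductive, Lewis-acid debenzylation. It sets out from 26, which is treated with BCl3 and pentamethylbenzene in CH2Cl2 at −78 °C and quenched and worked up under argon, giving 27 directly. No new compound is made on this way (entry F0).

**Further compounds**
F1 | step 16 | tert-butyl 2-[(3S,4S)-5,7-bis(benzyloxy)-4-[4-(benzyloxy)phenyl]-2-oxo-3,4-dihydro-2H-chromen-3-yl]acetate | O=C1Oc2cc(OCc3ccccc3)cc(OCc3ccccc3)c2[C@H](c2ccc(OCc3ccccc3)cc2)[C@@H]1CC(=O)OC(C)(C)C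
F2 | step 16 | 2-[(3S,4S)-5,7-bis(benzyloxy)-4-[4-(benzyloxy)phenyl]-2-oxo-3,4-dihydro-2H-chromen-3-yl]acetic acid | O=C1Oc2cc(OCc3ccccc3)cc(OCc3ccccc3)c2[C@H](c2ccc(OCc3ccccc3)cc2)[C@@H]1CC(=O)O
F3 | step 16 | 1-{2-[(3S,4S)-5,7-bis(benzyloxy)-4-[4-(benzyloxy)phenyl]-2-oxo-3,4-dihydro-2H-chromen-3-yl]acetyl}-1H-imidazole | O=C1Oc2cc(OCc3ccccc3)cc(OCc3ccccc3)c2[C@H](c2ccc(OCc3ccccc3)cc2)[C@@H]1CC(=O)n1ccnc1
F4 | step 10 | tert-butyl (E)-4-oxobut-2-enoate | CC(C)(C)OC(=O)/C=C/C=O
F0 | step 17 | none | none
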